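**Retrosynthetic overview**
- Target ⇐ bis(α-methylene) dilactone: one hydrogenation sets both methyl stereocentres (exo face of the fused lactone; face anti to the pyrrole in the side lactone).
- Side lactone ⇐ pyrrole-2-carbaldehyde + methyl 2-(bromomethyl)acrylate (catalytic asymmetric 2-(alkoxycarbonyl)allylation); aldehyde ⇐ Vilsmeier formylation.
- Pyrrole and azepine rings ⇐ one-pot intramolecular Paal–Knorr condensation of a cyclohexanone carrying a CH2CHO arm and a 4-azidobutyl arm.
- Ethyl and azidobutyl groups ⇐ anti,anti conjugate addition/enolate alkylation on a bicyclic enone.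
- Key step: tandem vinyl-radical 5-exo cyclization/α-keto-radical allylation of an iodoallyl acetal of (S)-4-hydroxycyclohexenone, which fixes the cis ring fusion. Ring order: cyclohexane (bought) → fused lactone ring → pyrrole + azepine → side lactone.

Assumption: enantiopure (4S)-4-hydroxycyclohex-2-en-1-one and 1-azido-4-iodobutane are bought as catalogue compounds. Bicyclic intermediates carry 1-benzofuran locants; tetracycles carry the locants of 12-oxa-4-azatetracyclo[7.6.1.0(4,16).0(11,15)]hexadecane.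

**Step 1**
Reactants: 1 (4S)-4-hydroxycyclohex-2-en-1-one; 2 methoxyallene
Product: 3 (4S)-4-[(2-iodo-1-methoxyprop-2-en-1-yl)oxy]cyclohex-2-en-1-one (both acetal epimers)
Conditions: N-iodosuccinimide (1.3 equiv), 2 (2 equiv), CH2Cl2, −78 to −30 °C
Reagents that add atoms: N-iodosuccinimide, O=C1CCC(=O)N1I
Why: Iodoalkoxylation (cohalogenation) of the enol-ether C=C of the alkoxyallene gives an oxocarbenium ion that the secondary alcohol captures, installing a 2-iodoallyl mixed-acetal tether without touching the carbinol stereocentre (the new acetal centre is a mixture that is erased in step 5).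

**Step 2**
Reactants: 3 (4S)-4-[(2-iodo-1-methoxyprop-2-en-1-yl)oxy]cyclohex-2-en-1-one
Product: 6 (3aS,7aS)-2-methoxy-3-methylidene-4-(prop-2-en-1-yl)hexahydro-1-benzofuran-5(2H)-one (cis-fused; epimers at C-2 and C-4), via vinyl radical 4 (not isolated), via alpha-keto radical 5 (not isolated)
Conditions: CH2=CHCH2SnBu3 (3 equiv), AIBN (0.2 equiv), benzene, 80 °C
Reagents that add atoms: allyltributylstannane, C=CC[Sn](CCCC)(CCCC)CCCC
Why: Stork-type tandem radical cyclization–trapping (Ueno–Stork haloacetal cyclization joined to a Keck allylation) in which Bu3Sn• abstracts iodine, the vinyl radical closes 5-exo-trig onto the enone β-carbon from the face that carries the tether oxygen, which enforces the cis ring fusion and so sets C-3a, and the electrophilic α-keto radical is allylated by the stannane, releasing Bu3Sn• to carry the chain.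

**Step 3**
Reactants: 6 (3aS,7aS)-2-methoxy-3-methylidene-4-(prop-2-en-1-yl)hexahydro-1-benzofuran-5(2H)-one
Product: 8 (3aS,7aS)-2-methoxy-3-methylidene-4-(prop-2-en-1-yl)-3,3a,4,7a-tetrahydro-1-benzofuran-5(2H)-one, via lithium enolate 7 (not isolated)
Conditions: LiN(i-Pr)2 (1.05 equiv), THF, −78 °C; then PhS(Cl)=N-t-Bu (1.2 equiv), −78 °C
Reagents that add atoms: none
Why: Kinetic deprotonation at the only methylene α-carbon (C-6, the other α-carbon being tertiary) followed by Mukaiyama dehydrogenation (S-sulfenylation of the enolate and syn-elimination) gives the C6=C7 enone regioselectively, and no stereocentre is formed.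

**Step 4**
Reactants: 8 (3aS,7aS)-2-methoxy-3-methylidene-4-(prop-2-en-1-yl)-3,3a,4,7a-tetrahydro-1-benzofuran-5(2H)-one; 9 1-azido-4-iodobutane
Product: 11 (3aS,6R,7R,7aS)-6-(4-azidobutyl)-7-ethyl-2-methoxy-3-methylidene-4-(prop-2-en-1-yl)hexahydro-1-benzofuran-5(2H)-one, via lithium enolate 10 (not isolated)
Conditions: Et2CuLi (from EtLi, CuI), Et2O–THF, −78 °C; then 9 (3 equiv), HMPA, −40 to 0 °C; aq NH4Cl
Reagents that add atoms: ethyllithium, [Li]CC
Why: Conjugate addition–enolate alkylation (three-component coupling) in which the cuprate adds to C-7 on the convex face anti to the ring-fusion C–O bond (ethyl trans to oxygen) and the regiodefined enolate is alkylated at C-6 anti to the new ethyl group, the 6,7-trans all-equatorial isomer also being the thermodynamic one at this epimerizable centre.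

**Step 5**
Reactants: 11 (3aS,6R,7R,7aS)-6-(4-azidobutyl)-7-ethyl-2-methoxy-3-methylidene-4-(prop-2-en-1-yl)hexahydro-1-benzofuran-5(2H)-one
Product: 13 (3aS,6R,7R,7aS)-6-(4-azidobutyl)-7-ethyl-3-methylidene-4-(prop-2-en-1-yl)hexahydro-1-benzofuran-2,5-dione, via lactol 12 (not isolated)
Conditions: CrO3, H2SO4, H2O, acetone, 0 °C
Reagents that add atoms: water, O
Why: Acidic hydrolysis of the methyl acetal to the lactol and chromic acid oxidation (Jones oxidation) give the α-methylene-γ-lactone, the acetal epimers converge, and no stereocentre is touched.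

**Step 6**
Reactants: 13 (3aS,6R,7R,7aS)-6-(4-azidobutyl)-7-ethyl-3-methylidene-4-(prop-2-en-1-yl)hexahydro-1-benzofuran-2,5-dione
Product: 16 (9R,10R,11S,15S)-10-ethyl-14-methylidene-12-oxa-4-azatetracyclo[7.6.1.0(4,16).0(11,15)]hexadeca-1(16),2-dien-13-one, via keto aldehyde 14 (not isolated), via amino keto aldehyde 15 (not isolated)
Conditions: O3, CH2Cl2, −78 °C (Sudan Red 7B end point); PPh3 (3 equiv), −78 °C to rt; then THF–H2O, AcOH, 50 °C, 0.01 M
Reagents that add atoms: none
Why: Chemoselective ozonolysis of the electron-rich allyl group (the conjugated exo-methylene reacts far more slowly), Staudinger reduction of the azide and intramolecular Paal–Knorr condensation of the amine with the 1,4-keto aldehyde build the pyrrole and the seven-membered ring in one pot and erase the epimeric C-4 centre, while the centre next to the ketone keeps its thermodynamically preferred trans arrangement.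

**Step 7**
Reactants: 16 (9R,10R,11S,15S)-10-ethyl-14-methylidene-12-oxa-4-azatetracyclo[7.6.1.0(4,16).0(11,15)]hexadeca-1(16),2-dien-13-one
Product: 18 (9R,10R,11S,15S)-10-ethyl-14-methylidene-13-oxo-12-oxa-4-azatetracyclo[7.6.1.0(4,16).0(11,15)]hexadeca-1(16),2-diene-3-carbaldehyde, via iminium salt 17 (not isolated)
Conditions: POCl3 (1.2 equiv), DMF, 0 °C to rt; then aq NaOAc
Reagents that add atoms: N,N-dimethylformamide, CN(C)C=O; water, O
Why: Vilsmeier–Haack formylation goes to the only free α-position of the electron-rich 1,2,3-trialkylpyrrole and creates no stereocentre.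

**Step 8**
Reactants: 18 (9R,10R,11S,15S)-10-ethyl-14-methylidene-13-oxo-12-oxa-4-azatetracyclo[7.6.1.0(4,16).0(11,15)]hexadeca-1(16),2-diene-3-carbaldehyde; 19 methyl 2-(bromomethyl)prop-2-enoate
Product: 21 (9R,10R,11S,15S)-10-ethyl-14-methylidene-3-[(2S)-4-methylidene-5-oxooxolan-2-yl]-12-oxa-4-azatetracyclo[7.6.1.0(4,16).0(11,15)]hexadeca-1(16),2-dien-13-one, via silyl ether 20 (not isolated)
Conditions: 19 (2 equiv), CrCl2 (10 mol %), chiral 1,8-bis(4-isopropyloxazolin-2-yl)carbazole ligand (12 mol %, enantiomer giving Si-face attack), Mn powder (2 equiv), Me3SiCl (2 equiv), i-Pr2NEt (cat.), THF, rt; then Bu4NF, AcOH, THF, 0 °C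
Reagents that add atoms: none
Why: Catalytic asymmetric Nozaki–Hiyama–Kishi-type 2-(alkoxycarbonyl)allylation in which the ligated allylchromium species (trivalent chromium) adds to the Si face of the aldehyde under catalyst control (the core stereocentres are remote), setting the (S)-carbinol, and the alkoxide freed on desilylation lactonizes onto the methyl ester under buffered, non-acidic conditions that keep the pyrrolyl carbinol from ionizing.

**Step 9**
Reactants: 21 (9R,10R,11S,15S)-10-ethyl-14-methylidene-3-[(2S)-4-methylidene-5-oxooxolan-2-yl]-12-oxa-4-azatetracyclo[7.6.1.0(4,16).0(11,15)]hexadeca-1(16),2-dien-13-one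
Product: 22 (9R,10R,11S,14R,15R)-10-ethyl-14-methyl-3-[(2S,4S)-4-methyl-5-oxooxolan-2-yl]-12-oxa-4-azatetracyclo[7.6.1.0(4,16).0(11,15)]hexadeca-1(16),2-dien-13-one (target)
Conditions: H2 (1 atm), RhCl(PPh3)3 (10 mol %), benzene–EtOH, rt
Reagents that add atoms: none
Why: Homogeneous hydrogenation delivers hydrogen to each exocyclic alkene from its open face, namely the convex face of the cis-fused lactone (hydrogen syn to both ring-fusion hydrogens, methyl cis to the pyrrole carbon) and the face anti to the pyrrolyl group of the side lactone (2,4-cis), while RhCl(PPh3)3 avoids isomerization to the butenolide and hydrogenolysis of the pyrrolylic C–O bond.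

**Compound list**
1 | (4S)-4-hydroxycyclohex-2-en-1-one | O=C1C=C[C@@H](O)CC1 | starting material
2 | methoxyallene (1-methoxypropa-1,2-diene) | COC=C=C | starting material
3 | (4S)-4-[(2-iodo-1-methoxyprop-2-en-1-yl)oxy]cyclohex-2-en-1-one (both acetal epimers) | O=C1C=C[C@@H](OC(OC)C(I)=C)CC1 | intermediate
4 | vinyl radical formed from 3 by loss of iodine | O=C1C=C[C@@H](OC(OC)[C]=C)CC1 | intermediate
5 | cis-fused cyclized α-keto radical (radical at C-4) | O=C1CC[C@@H]2OC(OC)C(=C)[C@@H]2[CH]1 | intermediate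
6 | (3aS,7aS)-2-methoxy-3-methylidene-4-(prop-2-en-1-yl)hexahydro-1-benzofuran-5(2H)-one (epimers at C-2 and C-4, allyl mainly trans to the C3–C3a bond) | O=C1CC[C@@H]2OC(OC)C(=C)[C@@H]2C1CC=C | intermediate
7 | lithium C5–C6 enolate of 6 | [Li+].[O-]C1=CC[C@@H]2OC(OC)C(=C)[C@@H]2C1CC=C | intermediate
8 | (3aS,7aS)-2-methoxy-3-methylidene-4-(prop-2-en-1-yl)-3,3a,4,7a-tetrahydro-1-benzofuran-5(2H)-one | O=C1C=C[C@@H]2OC(OC)C(=C)[C@@H]2C1CC=C | intermediate
9 | 1-azido-4-iodobutane | [N-]=[N+]=NCCCCI | starting material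
10 | lithium C5–C6 enolate of the (7R)-7-ethyl ketone | [Li+].CC[C@H]1[C@@H]2OC(OC)C(=C)[C@@H]2C(CC=C)C([O-])=C1 | intermediate
11 | (3aS,6R,7R,7aS)-6-(4-azidobutyl)-7-ethyl-2-methoxy-3-methylidene-4-(prop-2-en-1-yl)hexahydro-1-benzofuran-5(2H)-one | CC[C@H]1[C@@H]2OC(OC)C(=C)[C@@H]2C(CC=C)C(=O)[C@@H]1CCCCN=[N+]=[N-] | intermediate
12 | (3aS,6R,7R,7aS)-6-(4-azidobutyl)-7-ethyl-2-hydroxy-3-methylidene-4-(prop-2-en-1-yl)hexahydro-1-benzofuran-5(2H)-one (lactol) | CC[C@H]1[C@@H]2OC(O)C(=C)[C@@H]2C(CC=C)C(=O)[C@@H]1CCCCN=[N+]=[N-] | intermediate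
13 | (3aS,6R,7R,7aS)-6-(4-azidobutyl)-7-ethyl-3-methylidene-4-(prop-2-en-1-yl)hexahydro-1-benzofuran-2,5-dione | CC[C@H]1[C@@H]2OC(=O)C(=C)[C@@H]2C(CC=C)C(=O)[C@@H]1CCCCN=[N+]=[N-] | intermediate
14 | 2-[(3aS,6R,7R,7aS)-6-(4-azidobutyl)-7-ethyl-3-methylidene-2,5-dioxooctahydro-1-benzofuran-4-yl]acetaldehyde | CC[C@H]1[C@@H]2OC(=O)C(=C)[C@@H]2C(CC=O)C(=O)[C@@H]1CCCCN=[N+]=[N-] | intermediate
15 | 2-[(3aS,6R,7R,7aS)-6-(4-aminobutyl)-7-ethyl-3-methylidene-2,5-dioxooctahydro-1-benzofuran-4-yl]acetaldehyde | CC[C@H]1[C@@H]2OC(=O)C(=C)[C@@H]2C(CC=O)C(=O)[C@@H]1CCCCN | intermediate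
16 | (9R,10R,11S,15S)-10-ethyl-14-methylidene-12-oxa-4-azatetracyclo[7.6.1.0(4,16).0(11,15)]hexadeca-1(16),2-dien-13-one | CC[C@H]1[C@@H]2OC(=O)C(=C)[C@@H]2c2ccn3c2[C@@H]1CCCC3 | intermediate
17 | N,N-dimethyliminium chloride of aldehyde 18 | CC[C@H]1[C@@H]2OC(=O)C(=C)[C@@H]2c2cc(C=[N+](C)C)n3c2[C@@H]1CCCC3.[Cl-] | intermediate
18 | (9R,10R,11S,15S)-10-ethyl-14-methylidene-13-oxo-12-oxa-4-azatetracyclo[7.6.1.0(4,16).0(11,15)]hexadeca-1(16),2-diene-3-carbaldehyde | CC[C@H]1[C@@H]2OC(=O)C(=C)[C@@H]2c2cc(C=O)n3c2[C@@H]1CCCC3 | intermediate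
19 | methyl 2-(bromomethyl)prop-2-enoate | COC(=O)C(=C)CBr | starting material
20 | methyl (4S)-2-methylidene-4-(trimethylsilyloxy)-4-(tetracyclic pyrrol-3-yl)butanoate | CC[C@H]1[C@@H]2OC(=O)C(=C)[C@@H]2c2cc([C@@H](O[Si](C)(C)C)CC(=C)C(=O)OC)n3c2[C@@H]1CCCC3 | intermediate
21 | (9R,10R,11S,15S)-10-ethyl-14-methylidene-3-[(2S)-4-methylidene-5-oxooxolan-2-yl]-12-oxa-4-azatetracyclo[7.6.1.0(4,16).0(11,15)]hexadeca-1(16),2-dien-13-one | CC[C@H]1[C@@H]2OC(=O)C(=C)[C@@H]2c2cc([C@@H]3CC(=C)C(=O)O3)n3c2[C@@H]1CCCC3 | intermediate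
22 | (9R,10R,11S,14R,15R)-10-ethyl-14-methyl-3-[(2S,4S)-4-methyl-5-oxooxolan-2-yl]-12-oxa-4-azatetracyclo[7.6.1.0(4,16).0(11,15)]hexadeca-1(16),2-dien-13-one | CC[C@H]1[C@@H]2OC(=O)[C@H](C)[C@@H]2c2cc([C@@H]3C[C@H](C)C(=O)O3)n3c2[C@@H]1CCCC3 | target

**Totals**
Total step count: 9. Longest linear sequence: 9 steps (1 → 22).

**Three steps most likely to fail, each with a fallback**

Step 2 (radical cascade): the α-keto radical may be reduced or may oligomerize before it is allylated. The fallback installs the allyl group before the radical step, so that only a plain reductive cyclization is asked of the radical. It sets out from 1: α-iodination (I2, pyridine, CH2Cl2) gives (4S)-4-hydroxy-2-iodocyclohex-2-en-1-one F1. Stille coupling (CH2=CHCH2SnBu3, PdCl2(PhCN)2, AsPh3, CuI, N-methylpyrrolidone) gives (4S)-4-hydroxy-2-(prop-2-en-1-yl)cyclohex-2-en-1-one F2. Iodoacetalization as in step 1 gives (4S)-4-[(2-iodo-1-methoxyprop-2-en-1-yl)oxy]-2-(prop-2-en-1-yl)cyclohex-2-en-1-one F3. A 5-exo vinyl-radical cyclization terminated by hydrogen transfer (Bu3SnH, AIBN, benzene, 80 °C) comes back to the route at 6.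

Step 4 (conjugate addition/alkylation): alkylation of the enolate with an unactivated primary iodide is slow, and the azide may not survive the organometallic medium. The fallback replaces alkylation by an aldol/dehydration/conjugate-reduction sequence with the nitrogen introduced last. It sets out from 8: the same cuprate addition is followed by aldol trapping of enolate 10 with 4-chlorobutanal (ZnCl2, −78 °C) to give (3aS,7R,7aS)-6-(4-chloro-1-hydroxybutyl)-7-ethyl-2-methoxy-3-methylidene-4-(prop-2-en-1-yl)hexahydro-1-benzofuran-5(2H)-one F4. Dehydration with the Burgess reagent gives (3aS,7R,7aS)-6-(4-chlorobutylidene)-7-ethyl-2-methoxy-3-methylidene-4-(prop-2-en-1-yl)hexahydro-1-benzofuran-5(2H)-one F5. Conjugate reduction with [CuH(PPh3)]6 and equilibration with DBU give (3aS,6R,7R,7aS)-6-(4-chlorobutyl)-7-ethyl-2-methoxy-3-methylidene-4-(prop-2-en-1-yl)hexahydro-1-benzofuran-5(2H)-one F6. Azide displacement (NaN3, NaI cat., DMF, 60 °C) comes back to the route at 11.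

Step 8 (asymmetric allylation): the electron-rich pyrrole aldehyde is a poor electrophile, and the enantioselectivity of the chromium catalyst on it is untested. The fallback sets the carbinol by asymmetric ketone reduction instead of carbonyl allylation, and bypasses 18. It sets out from 16: Friedel–Crafts acylation with itaconic anhydride (BF3·OEt2, ClCH2CH2Cl, 0 °C to rt; attack at the non-conjugated carbonyl) gives 2-methylidene-4-oxo-4-(tetracyclic pyrrol-3-yl)butanoic acid F7. Noyori transfer hydrogenation (RuCl(p-cymene)[(S,S)-TsDPEN], HCO2H–Et3N) gives (4S)-4-hydroxy-2-methylidene-4-(tetracyclic pyrrol-3-yl)butanoic acid F8, which lactonizes on concentration (or with a carbodiimide) and comes back to the route at 21.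

**Further compounds**
F1 | step 2 | (4S)-4-hydroxy-2-iodocyclohex-2-en-1-one | O=C1C(I)=C[C@@H](O)CC1
F2 | step 2 | (4S)-4-hydroxy-2-(prop-2-en-1-yl)cyclohex-2-en-1-one | O=C1C(CC=C)=C[C@@H](O)CC1
F3 | step 2 | (4S)-4-[(2-iodo-1-methoxyprop-2-en-1-yl)oxy]-2-(prop-2-en-1-yl)cyclohex-2-en-1-one | O=C1C(CC=C)=C[C@@H](OC(OC)C(I)=C)CC1
F4 | step 4 | (3aS,7R,7aS)-6-(4-chloro-1-hydroxybutyl)-7-ethyl-2-methoxy-3-methylidene-4-(prop-2-en-1-yl)hexahydro-1-benzofuran-5(2H)-one | CC[C@H]1[C@@H]2OC(OC)C(=C)[C@@H]2C(CC=C)C(=O)C1C(O)CCCCl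
F5 | step 4 | (3aS,7R,7aS)-6-(4-chlorobutylidene)-7-ethyl-2-methoxy-3-methylidene-4-(prop-2-en-1-yl)hexahydro-1-benzofuran-5(2H)-one | CC[C@H]1[C@@H]2OC(OC)C(=C)[C@@H]2C(CC=C)C(=O)C1=CCCCCl
F6 | step 4 | (3aS,6R,7R,7aS)-6-(4-chlorobutyl)-7-ethyl-2-methoxy-3-methylidene-4-(prop-2-en-1-yl)hexahydro-1-benzofuran-5(2H)-one | CC[C@H]1[C@@H]2OC(OC)C(=C)[C@@H]2C(CC=C)C(=O)[C@@H]1CCCCCl
F7 | step 8 | 2-methylidene-4-oxo-4-(tetracyclic pyrrol-3-yl)butanoic acid | CC[C@H]1[C@@H]2OC(=O)C(=C)[C@@H]2c2cc(C(=O)CC(=C)C(O)=O)n3c2[C@@H]1CCCC3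
F8 | step 8 | (4S)-4-hydroxy-2-methylidene-4-(tetracyclic pyrrol-3-yl)butanoic acid | CC[C@H]1[C@@H]2OC(=O)C(=C)[C@@H]2c2cc([C@@H](O)CC(=C)C(O)=O)n3c2[C@@H]1CCCC3
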